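Ring B is disconnected across C1–C6 and C4–C5 (spiro[5.5]undecane numbering: ring B C1–C5, spiro C6, ring A C7–C11). The key step is a Diels–Alder reaction of a 2-silyloxybutadiene (C1–C4) with the exocyclic enone C5=C6–C7=O of ring A. It exploits the 1,4-relationship between the spiro atom C6 and the alkylidene-bearing C3 of ring B, and the C7 methylidene next to C6 as a masked ketone. One operation closes ring B, creates the quaternary spiro carbon and places oxygen at C3. The precursor, (R)-4-bromo-3,3-dimethyl-2-methylidenecyclohexanone, comes from a stereospecific bromonium cyclisation; the spiro configuration is fixed later by a chiral-base desymmetrisation.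

Key step: step 6

Remark: the face on which the diene adds to 9 only decides which arm of ring B carries the transient enol ether; step 7 makes ring B symmetric, so this face is immaterial and the C6 configuration is set under reagent control in step 8.

Step 1
Reactants: 1 3-methylbut-2-en-1-ol
Product: 2 (2R)-2-bromo-3-chloro-3-methylbutan-1-ol
Conditions: NBS, ClTi(Oi-Pr)3, Ti(Oi-Pr)4 (cat.), chiral tridentate Schiff-base ligand (cat.), hexanes, −20 °C
Reagents that add atoms: N-bromosuccinimide, O=C1CCC(=O)N1Br; chlorotitanium triisopropoxide, CC(C)O[Ti](Cl)(OC(C)C)OC(C)C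
Why: Titanium-templated catalytic enantioselective bromochlorination of an allylic alcohol, in which the ligand-bound titanium alkoxide directs face-selective bromonium formation and delivers chloride anti to the tertiary carbon, should set the C–Br stereocentre (the later C10) as R with the appropriate ligand enantiomer.

Step 2
Reactants: 2 (2R)-2-bromo-3-chloro-3-methylbutan-1-ol
Product: 3 (2R)-2-bromo-3-chloro-3-methylbutyl trifluoromethanesulfonate
Conditions: Tf2O, 2,6-lutidine, CH2Cl2, −78 °C
Reagents that add atoms: trifluoromethanesulfonic anhydride, O=S(=O)(OS(=O)(=O)C(F)(F)F)C(F)(F)F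
Why: O-Sulfonylation of the primary alcohol activates it for C-alkylation without touching the stereocentre, and the triflate is used cold and crude.

Step 3
Reactants: 3 (2R)-2-bromo-3-chloro-3-methylbutyl trifluoromethanesulfonate; 4 ethyl (2E)-3-ethoxybut-2-enoate
Product: 6 ethyl (2E,6R)-6-bromo-7-chloro-3-ethoxy-7-methyloct-2-enoate, via lithium dienolate 5 (not isolated)
Conditions: LiN(i-Pr)2, THF, −78 °C; then 3, DMPU, −78 → −40 °C
Reagents that add atoms: none
Why: γ-Alkylation of the extended lithium enolate of a β-alkoxy enoate (a masked acetoacetate dianion) by SN2 displacement at the primary triflate leaves the remote C–Br centre untouched and delivers the future C7 ketone already capped as its enol ether.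

Step 4
Reactants: 6 ethyl (2E,6R)-6-bromo-7-chloro-3-ethoxy-7-methyloct-2-enoate
Product: 7 ethyl (5R)-5-bromo-2-ethoxy-6,6-dimethylcyclohex-1-ene-1-carboxylate
Conditions: (CF3)2CHOH, 2,6-di-tert-butyl-4-methylpyridine, 0 °C → rt
Reagents that add atoms: none
Why: Solvolytic bromonium cation–olefin cyclisation: ionisation of the tertiary chloride with anchimeric assistance by the neighbouring bromine gives a configurationally defined bromonium ion that is opened at the tertiary carbon by the α-carbon of the β-ethoxy enoate (its oxygen is capped, so only C-attack closes the six-membered ring), proton loss then restores the enol ether, and the C–Br centre is carried through stereospecifically.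

Step 5
Reactants: 7 ethyl (5R)-5-bromo-2-ethoxy-6,6-dimethylcyclohex-1-ene-1-carboxylate
Product: 9 (4R)-4-bromo-3,3-dimethyl-2-methylidenecyclohexan-1-one, via allylic alcohol 8 (not isolated)
Conditions: i-Bu2AlH, CH2Cl2, −78 °C; then 1 M HCl, THF, 0 °C
Reagents that add atoms: water, O
Why: 1,2-Reduction of the vinylogous carbonate ester to the γ-hydroxy enol ether, then acid-triggered loss of the allylic hydroxyl and hydrolysis of the resulting oxocarbenium ion (the classical enol-ether reduction route from a β-keto ester to an α-methylene ketone), places the exocyclic methylene regiospecifically on the carbon next to the gem-dimethyl group without affecting the stereocentre.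

Step 6
Reactants: 9 (4R)-4-bromo-3,3-dimethyl-2-methylidenecyclohexan-1-one; 10 2-(trimethylsilyloxy)buta-1,3-diene
Product: 11 (10R)-10-bromo-11,11-dimethyl-3-(trimethylsilyloxy)spiro[5.5]undec-2-en-7-one (C6 epimers)
Conditions: PhMe, 2,6-di-tert-butyl-4-methylphenol (cat.), 110 °C, sealed tube
Reagents that add atoms: none
Why: This is a normal-electron-demand Diels–Alder reaction between the s-cis-locked exocyclic enone (C5=C6–C7=O) and the electron-rich 2-silyloxydiene (C1=C2–C3(OSi)=C4), concerted but asynchronous with bonding to the unhindered methylene C5 leading; a stepwise Mukaiyama–Michael/ring-closure path would give the same product. The closest known reactions are the thermal and Lewis-acid [4+2] additions of 2-methylenecycloalkanones, including 3,3-dimethyl-2-methylenecyclohexanone, to isoprene-type and 2-silyloxy dienes. Ring B is closed in the [4+2] mode, the C4–C5 and C1–C6 σ-bonds forming suprafacially on both partners in one operation and generating the quaternary spiro carbon. C6 is only transiently stereogenic (while the enol ether marks one arm), so the π-facial course relative to C10–Br has no consequence and the adduct is carried on as whatever C6-epimer mixture forms. The selectivity needed is regiochemical: the largest HOMO coefficient of the diene (the CH2 next to C–OSi, future C4) pairs with the β-carbon of the enone (the exocyclic CH2, C5), which places oxygen at C3, 1,4 to the spiro atom. The neopentyl-type secondary bromide is inert under these neutral conditions, and the gem-dimethyl group should retard the hetero-Diels–Alder dimerisation typical of α-methylene ketones.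

Step 7
Reactants: 11 (10R)-10-bromo-11,11-dimethyl-3-(trimethylsilyloxy)spiro[5.5]undec-2-en-7-one (C6 epimers)
Product: 13 (10R)-10-bromo-11,11-dimethyl-7-methylidenespiro[5.5]undecan-3-one, via C7-methylidene silyl enol ether 12 (not isolated)
Conditions: Ph3PCH3Br, KOt-Bu, PhMe, 90 °C; then 1 M HCl, THF, rt
Reagents that add atoms: methyltriphenylphosphonium bromide, C[P+](c1ccccc1)(c1ccccc1)c1ccccc1.[Br-]
Why: Wittig methylenation of the hindered C7 ketone while the C3 carbonyl stays masked as its silyl enol ether, followed by acid hydrolysis to the C3 ketone, makes ring B constitutionally symmetric so that C6 ceases to be a stereocentre; the equatorial bromide has no anti-periplanar hydrogen and should survive the basic ylide.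

Step 8
Reactants: 13 (10R)-10-bromo-11,11-dimethyl-7-methylidenespiro[5.5]undecan-3-one
Product: 15 (6S,10R)-10-bromo-11,11-dimethyl-7-methylidenespiro[5.5]undec-1-en-3-one, via trimethylsilyl enol ether 14 (not isolated)
Conditions: (R,R)-bis(1-phenylethyl)amine, n-BuLi, LiCl, Me3SiCl (in situ quench), THF, −100 °C; then Pd(OAc)2, MeCN, rt
Reagents that add atoms: none
Why: Desymmetrising enolisation with a chiral lithium amide base followed by Saegusa–Ito oxidation: in the ring B chair that keeps the bulky CMe2 carbon C11 equatorial, the (R,R)-amide is expected, by analogy with 4-tert-butylcyclohexanone, to remove the axial α-proton of the arm lying cis to C10–Br (the (S,S)-amide would select the other arm), so that reagent control makes C6 S once divalent palladium dehydrogenates the trapped enol ether to the C1=C2 enone.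

Step 9
Reactants: 15 (6S,10R)-10-bromo-11,11-dimethyl-7-methylidenespiro[5.5]undec-1-en-3-one
Product: 16 (3Z,6S,10R)-10-bromo-3-(bromomethylidene)-11,11-dimethyl-7-methylidenespiro[5.5]undec-1-ene
Conditions: Ph3PCH2Br·Br, KOt-Bu, THF, −78 → 0 °C
Reagents that add atoms: (bromomethyl)triphenylphosphonium bromide, BrC[P+](c1ccccc1)(c1ccccc1)c1ccccc1.[Br-]
Why: Wittig bromomethylenation of the only remaining carbonyl (1,2-addition to the enone) gives the cross-conjugated bromodiene, in which the Z isomer, with bromine on the side of the flat vinylic C2–H instead of the C4 methylene, is expected to be favoured and would be separated from any E isomer by chromatography.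

Compound list
1 | 3-methylbut-2-en-1-ol | CC(C)=CCO | starting material
2 | (2R)-2-bromo-3-chloro-3-methylbutan-1-ol | OC[C@@H](Br)C(C)(C)Cl | intermediate
3 | (2R)-2-bromo-3-chloro-3-methylbutyl trifluoromethanesulfonate | O=S(=O)(OC[C@@H](Br)C(C)(C)Cl)C(F)(F)F | intermediate
4 | ethyl (2E)-3-ethoxybut-2-enoate | CCOC(=O)/C=C(\C)OCC | starting material
5 | lithium 1,3-diethoxybuta-1,3-dien-1-olate (dienolate of 4, not isolated) | C=C(OCC)C=C([O-])OCC.[Li+] | intermediate
6 | ethyl (2E,6R)-6-bromo-7-chloro-3-ethoxy-7-methyloct-2-enoate | CCOC(=O)/C=C(\CC[C@@H](Br)C(C)(C)Cl)OCC | intermediate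
7 | ethyl (5R)-5-bromo-2-ethoxy-6,6-dimethylcyclohex-1-ene-1-carboxylate | CCOC(=O)C1=C(OCC)CC[C@@H](Br)C1(C)C | intermediate
8 | [(5R)-5-bromo-2-ethoxy-6,6-dimethylcyclohex-1-en-1-yl]methanol (not isolated) | OCC1=C(OCC)CC[C@@H](Br)C1(C)C | intermediate
9 | (4R)-4-bromo-3,3-dimethyl-2-methylidenecyclohexan-1-one | C=C1C(=O)CC[C@@H](Br)C1(C)C | intermediate
10 | 2-(trimethylsilyloxy)buta-1,3-diene | C=CC(=C)O[Si](C)(C)C | starting material
11 | (10R)-10-bromo-11,11-dimethyl-3-(trimethylsilyloxy)spiro[5.5]undec-2-en-7-one (C6 epimers, C6 left open) | C[Si](C)(C)OC1=CCC2(CC1)C(=O)CC[C@@H](Br)C2(C)C | intermediate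
12 | [(10R)-10-bromo-11,11-dimethyl-7-methylidenespiro[5.5]undec-2-en-3-yl]oxy(trimethyl)silane (C6 epimers, not isolated) | C=C1CC[C@@H](Br)C(C)(C)C12CC=C(O[Si](C)(C)C)CC2 | intermediate
13 | (10R)-10-bromo-11,11-dimethyl-7-methylidenespiro[5.5]undecan-3-one | C=C1CC[C@@H](Br)C(C)(C)C12CCC(=O)CC2 | intermediate
14 | [(6S,10R)-10-bromo-11,11-dimethyl-7-methylidenespiro[5.5]undec-2-en-3-yl]oxy(trimethyl)silane (not isolated) | C=C1CC[C@@H](Br)C(C)(C)[C@@]12CC=C(O[Si](C)(C)C)CC2 | intermediate
15 | (6S,10R)-10-bromo-11,11-dimethyl-7-methylidenespiro[5.5]undec-1-en-3-one | C=C1CC[C@@H](Br)C(C)(C)[C@@]12C=CC(=O)CC2 | intermediate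
16 | (3Z,6S,10R)-10-bromo-3-(bromomethylidene)-11,11-dimethyl-7-methylidenespiro[5.5]undec-1-ene | C=C1CC[C@@H](Br)C(C)(C)[C@@]12C=C/C(=C\Br)CC2 | target

Total step count: 9. Longest linear sequence: 9 steps (from 1 to 16; compounds 4 and 10 are purchased).

Steps most likely to fail, in order of risk:

Step 8. The chiral base may discriminate poorly between the two diastereotopic α-methylene groups of ring B, or act in the opposite sense, so that both C6 epimers of the enone form. The fallback sets out from ketone 13. Both arms are dehydrogenated with IBX (DMSO, 80 °C) to the cross-conjugated dienone (10R)-10-bromo-11,11-dimethyl-7-methylidenespiro[5.5]undeca-1,4-dien-3-one F1, in which C6 is again non-stereogenic. Ligand-controlled copper hydride conjugate reduction of one of its two diastereotopic enone double bonds (Cu(OAc)2, chiral bisphosphine, hydrosilane, t-BuOH, PhMe) then comes back to enone 15, the ligand enantiomer being chosen to saturate the arm trans to C10–Br.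

Step 9. The oxaphosphetane may form with little preference for placing bromine on the C2 side, so that E and Z bromodienes arise in comparable amounts. The fallback sets out from enone 15. Dibromomethylenation with the ylide from (dibromomethyl)triphenylphosphonium bromide and KOt-Bu gives the geometry-free (6S,10R)-10-bromo-3-(dibromomethylidene)-11,11-dimethyl-7-methylidenespiro[5.5]undec-1-ene F2. Bromine–lithium exchange with n-BuLi at −105 °C is fastest at the more congested vinylic bromine, here the one cis to the C4 methylene. Protonation of the vinyllithium with MeOH, with retention, should then come back to the Z bromide 16.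

Step 4. The bromonium ion may be intercepted by the solvent or lose a proton before the enoate carbon attacks, or the oxocarbenium ion may shed its O-ethyl group. The fallback sets out from triflate 3. Alkylation of the dianion of ethyl acetoacetate (NaH, then n-BuLi, THF) gives ethyl (6R)-6-bromo-7-chloro-7-methyl-3-oxooctanoate F3. SnCl4 in CH2Cl2 ionises the tertiary chloride and the tin-chelated enol closes ring A on carbon to give ethyl (1R,3R)-3-bromo-2,2-dimethyl-6-oxocyclohexane-1-carboxylate F4 (C1 is epimerisable). O-Ethylation with triethyl orthoformate and catalytic H2SO4 in EtOH then comes back to enol ether 7.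

Further compounds
F1 | step 8 | (10R)-10-bromo-11,11-dimethyl-7-methylidenespiro[5.5]undeca-1,4-dien-3-one | C=C1CC[C@@H](Br)C(C)(C)C12C=CC(=O)C=C2
F2 | step 9 | (6S,10R)-10-bromo-3-(dibromomethylidene)-11,11-dimethyl-7-methylidenespiro[5.5]undec-1-ene | C=C1CC[C@@H](Br)C(C)(C)[C@@]12C=CC(=C(Br)Br)CC2
F3 | step 4 | ethyl (6R)-6-bromo-7-chloro-7-methyl-3-oxooctanoate | CCOC(=O)CC(=O)CC[C@@H](Br)C(C)(C)Cl
F4 | step 4 | ethyl (1R,3R)-3-bromo-2,2-dimethyl-6-oxocyclohexane-1-carboxylate | CCOC(=O)[C@H]1C(=O)CC[C@@H](Br)C1(C)C
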